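**Plan**

- Retrosynthesis: after removal of two silyl ethers and a redox detour at C4, ring C of the 3-arylchroman-4-one is cut at O1–C2 and at C4–C4a together, giving an aryl 2-arylacrylate. This ester is cut at its C–O bond into a ring A phenol and a ring B acrylic acid, and each prenyl–aryl bond is cut back to an aryl bromide.
- Enabling feature: O1 and C4a are ortho neighbours on ring A, and the C2–C3–C4 bridge between them is an acrylate unit. The C4 acyl carbon can therefore sit on O1 as an ester, shift to C4a (1,3-acyl shift), and the freed O1 then adds to the terminal CH2 (C2). C6 (para to O1) carries the prenyl group and C8 lies under the silyloxy group at C7, so C4a is the only open site.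
- Forward order: the ring A fragment (steps 1–3) and the ring B fragment (steps 4–7) are prenylated separately and joined as the ester (step 8). Ring C is closed last by photo-Fries rearrangement and oxa-Michael addition (step 9).
- Stereochemistry: C3 is benzylic and α to the C4 ketone, hence labile. The racemic ketone is funnelled into one isomer by transfer hydrogenation with dynamic kinetic resolution using RuCl[(R,R)-TsDPEN](p-cymene) (step 10, (3R,4R)-alcohol). Oxidation at C4 (step 11) leaves the (3R) centre, which afterwards meets no base.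

Key step: step 9

Remark: in 4-bromoresorcinol the hydroxyl para to bromine is assumed to react first with a bulky silyl chloride, and C3 of a 3-arylchroman-4-one is assumed to epimerize readily with amine bases.

**Route**

Step 1
Reactants: 1 4-bromobenzene-1,3-diol
Product: 3 1-bromo-4-(tert-butyldimethylsilyloxy)-2-(triisopropylsilyloxy)benzene, via mono-silyl ether 2 (not isolated)
Conditions: TBSCl (1.0 equiv), imidazole, CH2Cl2, −20 → 0 °C; then TIPSOTf, 2,6-lutidine, 0 → 20 °C
Reagents that add atoms: tert-butyldimethylsilyl chloride, CC(C)(C)[Si](C)(C)Cl; triisopropylsilyl trifluoromethanesulfonate, CC(C)[Si](OS(=O)(=O)C(F)(F)F)(C(C)C)C(C)C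
Why: Kinetic silylation with the bulky chloride should take the unhindered hydroxyl para to bromine (the ortho hydroxyl is shielded by bromine), and the triflate then caps the hindered hydroxyl, so the two oxygens carry silyl groups of different lability (selective O-silylation).

Step 2
Reactants: 3 1-bromo-4-(tert-butyldimethylsilyloxy)-2-(triisopropylsilyloxy)benzene
Product: 5 4-(tert-butyldimethylsilyloxy)-1-(3-methylbut-2-en-1-yl)-2-(triisopropylsilyloxy)benzene, via aryllithium 4 (not isolated)
Conditions: n-BuLi, THF, −78 °C; then CuBr·SMe2 (10 mol%), prenyl bromide, −78 → 0 °C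
Reagents that add atoms: prenyl bromide (1-bromo-3-methylbut-2-ene), CC(C)=CCBr
Why: Bromine–lithium exchange at −78 °C should outrun retro-Brook migration of the bulky triisopropylsilyl group, and copper-catalysed allylic substitution of prenyl bromide at its unsubstituted terminus (SN2 mode) gives the linear prenyl arene.

Step 3
Reactants: 5 4-(tert-butyldimethylsilyloxy)-1-(3-methylbut-2-en-1-yl)-2-(triisopropylsilyloxy)benzene
Product: 6 4-(3-methylbut-2-en-1-yl)-3-(triisopropylsilyloxy)phenol
Conditions: K2CO3 (0.2 equiv), MeOH/THF, 0 °C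
Reagents that add atoms: none
Why: Base-catalysed methanolysis cleaves the unhindered aryl tert-butyldimethylsilyl ether far faster than the aryl triisopropylsilyl ether shielded by the ortho prenyl group (selective desilylation).

Step 4
Reactants: 7 methyl 2-(3-bromo-4-hydroxyphenyl)acetate
Product: 8 methyl 2-[4-hydroxy-3-(3-methylbut-2-en-1-yl)phenyl]acetate
Conditions: Bu3Sn(prenyl), Pd(PPh3)4 (5 mol%), DMF, 100 °C
Reagents that add atoms: tributyl(3-methylbut-2-en-1-yl)stannane, CC(C)=CC[Sn](CCCC)(CCCC)CCCC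
Why: Stille coupling (oxidative addition of the aryl bromide to zerovalent palladium, transmetalation of the allylic stannane, reductive elimination) should give the linear prenyl arene under neutral conditions that tolerate the free phenol and the ester.

Step 5
Reactants: 8 methyl 2-[4-hydroxy-3-(3-methylbut-2-en-1-yl)phenyl]acetate
Product: 9 methyl 2-[3-(3-methylbut-2-en-1-yl)-4-(triisopropylsilyloxy)phenyl]acetate
Conditions: TIPSCl, imidazole, DMF, 20 → 40 °C
Reagents that add atoms: triisopropylsilyl chloride, CC(C)[Si](Cl)(C(C)C)C(C)C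
Why: Standard silylation of a phenol, with the triisopropylsilyl ether chosen because it should withstand the basic steps 6 and 7.

Step 6
Reactants: 9 methyl 2-[3-(3-methylbut-2-en-1-yl)-4-(triisopropylsilyloxy)phenyl]acetate
Product: 11 methyl 2-[3-(3-methylbut-2-en-1-yl)-4-(triisopropylsilyloxy)phenyl]prop-2-enoate, via aldol adduct 10 (not isolated)
Conditions: (CH2O)n, K2CO3, n-Bu4NI (10 mol%), toluene, 80 °C
Reagents that add atoms: paraformaldehyde (as formaldehyde), C=O
Why: Aldol addition of the ester enolate to formaldehyde followed by E1cB loss of water gives the 2-arylacrylate (α-methylenation of an arylacetate under phase-transfer conditions).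

Step 7
Reactants: 11 methyl 2-[3-(3-methylbut-2-en-1-yl)-4-(triisopropylsilyloxy)phenyl]prop-2-enoate
Product: 13 2-[3-(3-methylbut-2-en-1-yl)-4-(triisopropylsilyloxy)phenyl]prop-2-enoic acid, via lithium carboxylate 12 (not isolated)
Conditions: LiOH, THF/H2O, 0 °C; then 1 M HCl to pH 3
Reagents that add atoms: lithium hydroxide, [Li+].[OH-]
Why: Saponification of the unhindered methyl ester at 0 °C should be faster than attack of hydroxide on the hindered aryl silyl ether or on the acrylate double bond.

Step 8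
Reactants: 6 4-(3-methylbut-2-en-1-yl)-3-(triisopropylsilyloxy)phenol; 13 2-[3-(3-methylbut-2-en-1-yl)-4-(triisopropylsilyloxy)phenyl]prop-2-enoic acid
Product: 14 4-(3-methylbut-2-en-1-yl)-3-(triisopropylsilyloxy)phenyl 2-[3-(3-methylbut-2-en-1-yl)-4-(triisopropylsilyloxy)phenyl]prop-2-enoate
Conditions: DCC, DMAP (10 mol%), CH2Cl2, 0 → 20 °C
Reagents that add atoms: none
Why: Carbodiimide activation with DMAP as acyl-transfer catalyst (Steglich esterification) acylates the only free hydroxyl of 6 under neutral conditions that leave the acrylate untouched.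

Step 9
Reactants: 14 4-(3-methylbut-2-en-1-yl)-3-(triisopropylsilyloxy)phenyl 2-[3-(3-methylbut-2-en-1-yl)-4-(triisopropylsilyloxy)phenyl]prop-2-enoate
Product: 17 rac-6-(3-methylbut-2-en-1-yl)-3-[3-(3-methylbut-2-en-1-yl)-4-(triisopropylsilyloxy)phenyl]-7-(triisopropylsilyloxy)chroman-4-one, via cyclohexadienone 15 (not isolated), via hydroxyaryl enone 16 (not isolated)
Conditions: hν (254 nm, quartz), degassed cyclohexane (5 mM), 20 °C; then Et3N (0.2 equiv), 20 °C
Reagents that add atoms: none
Why: Excitation of the aryl ester cleaves the O1–C(acyl) bond homolytically and the caged aryloxyl/acyl radical pair recombines at the free ortho carbon to give dienone 15, which tautomerizes to the hydrogen-bonded enone 16 (C4–C4a formed); once the lamp is off, Et3N triggers oxa-Michael addition of O1 to the terminal CH2 and C-protonation of the enol (O1–C2 formed). The closest known reaction type is the photo-Fries rearrangement of aryl esters of α,β-unsaturated acids followed by base-mediated closure to chroman-4-ones. Ring C closes in the 6-endo-trig mode. The new C3 centre arises by uncontrolled protonation and is racemic by design, because C3 is set in step 10. The step needs ortho selectivity at the future C4a, which the substrate secures because the para carbon carries the prenyl group and the other ortho carbon lies between the two oxygens under the bulky silyloxy group; the silyl groups also block photocyclization of the ortho-prenylphenols. Enone 16 is shielded from secondary photochemistry by excited-state proton transfer in its O–H···O=C bond, which is why ring closure is held back until irradiation has ended.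

Step 10
Reactants: 17 rac-6-(3-methylbut-2-en-1-yl)-3-[3-(3-methylbut-2-en-1-yl)-4-(triisopropylsilyloxy)phenyl]-7-(triisopropylsilyloxy)chroman-4-one
Product: 18 (3R,4R)-6-(3-methylbut-2-en-1-yl)-3-[3-(3-methylbut-2-en-1-yl)-4-(triisopropylsilyloxy)phenyl]-7-(triisopropylsilyloxy)chroman-4-ol
Conditions: RuCl[(R,R)-TsDPEN](p-cymene) (2 mol%), HCO2H/Et3N (1:1), EtOAc, 40 °C
Reagents that add atoms: none
Why: Noyori–Ikariya asymmetric transfer hydrogenation under dynamic kinetic resolution: Et3N epimerizes C3 through the enol faster than the ketone is reduced, and the (R,R)-catalyst should reduce only the (3R)-ketone with hydride delivery anti to the C3 aryl group, which sets C4 as R and fixes C3 as R in the cis alcohol.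

Step 11
Reactants: 18 (3R,4R)-6-(3-methylbut-2-en-1-yl)-3-[3-(3-methylbut-2-en-1-yl)-4-(triisopropylsilyloxy)phenyl]-7-(triisopropylsilyloxy)chroman-4-ol
Product: 19 (3R)-6-(3-methylbut-2-en-1-yl)-3-[3-(3-methylbut-2-en-1-yl)-4-(triisopropylsilyloxy)phenyl]-7-(triisopropylsilyloxy)chroman-4-one
Conditions: Dess–Martin periodinane, CH2Cl2, 0 → 20 °C
Reagents that add atoms: none
Why: Dess–Martin oxidation of the benzylic alcohol runs under neutral to weakly acidic conditions, so the ketone should be restored without enolization and C3 keeps its R configuration.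

Step 12
Reactants: 19 (3R)-6-(3-methylbut-2-en-1-yl)-3-[3-(3-methylbut-2-en-1-yl)-4-(triisopropylsilyloxy)phenyl]-7-(triisopropylsilyloxy)chroman-4-one
Product: 20 (3R)-7-hydroxy-3-[4-hydroxy-3-(3-methylbut-2-en-1-yl)phenyl]-6-(3-methylbut-2-en-1-yl)chroman-4-one
Conditions: KHF2, MeOH/THF, 20 °C
Reagents that add atoms: none
Why: Bifluoride in methanol cleaves aryl silyl ethers under weakly acidic conditions, under which neither enolization at C3 nor cyclization of the ortho-prenylphenols is expected.

**Compound list**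

1 | 4-bromobenzene-1,3-diol | Oc1ccc(Br)c(O)c1 | starting material
2 | 2-bromo-5-(tert-butyldimethylsilyloxy)phenol (not isolated) | CC(C)(C)[Si](C)(C)Oc1ccc(Br)c(O)c1 | intermediate
3 | 1-bromo-4-(tert-butyldimethylsilyloxy)-2-(triisopropylsilyloxy)benzene | CC(C)(C)[Si](C)(C)Oc1ccc(Br)c(O[Si](C(C)C)(C(C)C)C(C)C)c1 | intermediate
4 | [4-(tert-butyldimethylsilyloxy)-2-(triisopropylsilyloxy)phenyl]lithium (not isolated) | [Li]c1ccc(O[Si](C)(C)C(C)(C)C)cc1O[Si](C(C)C)(C(C)C)C(C)C | intermediate
5 | 4-(tert-butyldimethylsilyloxy)-1-(3-methylbut-2-en-1-yl)-2-(triisopropylsilyloxy)benzene | CC(C)=CCc1ccc(O[Si](C)(C)C(C)(C)C)cc1O[Si](C(C)C)(C(C)C)C(C)C | intermediate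
6 | 4-(3-methylbut-2-en-1-yl)-3-(triisopropylsilyloxy)phenol | CC(C)=CCc1ccc(O)cc1O[Si](C(C)C)(C(C)C)C(C)C | intermediate
7 | methyl 2-(3-bromo-4-hydroxyphenyl)acetate | COC(=O)Cc1ccc(O)c(Br)c1 | starting material
8 | methyl 2-[4-hydroxy-3-(3-methylbut-2-en-1-yl)phenyl]acetate | COC(=O)Cc1ccc(O)c(CC=C(C)C)c1 | intermediate
9 | methyl 2-[3-(3-methylbut-2-en-1-yl)-4-(triisopropylsilyloxy)phenyl]acetate | COC(=O)Cc1ccc(O[Si](C(C)C)(C(C)C)C(C)C)c(CC=C(C)C)c1 | intermediate
10 | methyl 3-hydroxy-2-[3-(3-methylbut-2-en-1-yl)-4-(triisopropylsilyloxy)phenyl]propanoate, racemic (not isolated) | COC(=O)C(CO)c1ccc(O[Si](C(C)C)(C(C)C)C(C)C)c(CC=C(C)C)c1 | intermediate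
11 | methyl 2-[3-(3-methylbut-2-en-1-yl)-4-(triisopropylsilyloxy)phenyl]prop-2-enoate | COC(=O)C(=C)c1ccc(O[Si](C(C)C)(C(C)C)C(C)C)c(CC=C(C)C)c1 | intermediate
12 | lithium 2-[3-(3-methylbut-2-en-1-yl)-4-(triisopropylsilyloxy)phenyl]prop-2-enoate (not isolated) | [Li+].[O-]C(=O)C(=C)c1ccc(O[Si](C(C)C)(C(C)C)C(C)C)c(CC=C(C)C)c1 | intermediate
13 | 2-[3-(3-methylbut-2-en-1-yl)-4-(triisopropylsilyloxy)phenyl]prop-2-enoic acid | OC(=O)C(=C)c1ccc(O[Si](C(C)C)(C(C)C)C(C)C)c(CC=C(C)C)c1 | intermediate
14 | 4-(3-methylbut-2-en-1-yl)-3-(triisopropylsilyloxy)phenyl 2-[3-(3-methylbut-2-en-1-yl)-4-(triisopropylsilyloxy)phenyl]prop-2-enoate | C=C(C(=O)Oc1ccc(CC=C(C)C)c(O[Si](C(C)C)(C(C)C)C(C)C)c1)c1ccc(O[Si](C(C)C)(C(C)C)C(C)C)c(CC=C(C)C)c1 | intermediate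
15 | 4-(3-methylbut-2-en-1-yl)-6-{2-[3-(3-methylbut-2-en-1-yl)-4-(triisopropylsilyloxy)phenyl]prop-2-enoyl}-3-(triisopropylsilyloxy)cyclohexa-2,4-dien-1-one, racemic (not isolated) | O=C1C=C(O[Si](C(C)C)(C(C)C)C(C)C)C(CC=C(C)C)=CC1C(=O)C(=C)c1ccc(O[Si](C(C)C)(C(C)C)C(C)C)c(CC=C(C)C)c1 | intermediate
16 | 1-[2-hydroxy-5-(3-methylbut-2-en-1-yl)-4-(triisopropylsilyloxy)phenyl]-2-[3-(3-methylbut-2-en-1-yl)-4-(triisopropylsilyloxy)phenyl]prop-2-en-1-one (not isolated) | C=C(C(=O)c1cc(CC=C(C)C)c(O[Si](C(C)C)(C(C)C)C(C)C)cc1O)c1ccc(O[Si](C(C)C)(C(C)C)C(C)C)c(CC=C(C)C)c1 | intermediate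
17 | rac-6-(3-methylbut-2-en-1-yl)-3-[3-(3-methylbut-2-en-1-yl)-4-(triisopropylsilyloxy)phenyl]-7-(triisopropylsilyloxy)chroman-4-one | CC(C)=CCc1cc(C2COc3cc(O[Si](C(C)C)(C(C)C)C(C)C)c(CC=C(C)C)cc3C2=O)ccc1O[Si](C(C)C)(C(C)C)C(C)C | intermediate
18 | (3R,4R)-6-(3-methylbut-2-en-1-yl)-3-[3-(3-methylbut-2-en-1-yl)-4-(triisopropylsilyloxy)phenyl]-7-(triisopropylsilyloxy)chroman-4-ol (3,4-cis) | CC(C)=CCc1cc([C@@H]2COc3cc(O[Si](C(C)C)(C(C)C)C(C)C)c(CC=C(C)C)cc3[C@@H]2O)ccc1O[Si](C(C)C)(C(C)C)C(C)C | intermediate
19 | (3R)-6-(3-methylbut-2-en-1-yl)-3-[3-(3-methylbut-2-en-1-yl)-4-(triisopropylsilyloxy)phenyl]-7-(triisopropylsilyloxy)chroman-4-one | CC(C)=CCc1cc([C@@H]2COc3cc(O[Si](C(C)C)(C(C)C)C(C)C)c(CC=C(C)C)cc3C2=O)ccc1O[Si](C(C)C)(C(C)C)C(C)C | intermediate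
20 | (3R)-7-hydroxy-3-[4-hydroxy-3-(3-methylbut-2-en-1-yl)phenyl]-6-(3-methylbut-2-en-1-yl)chroman-4-one | CC(C)=CCc1cc([C@@H]2COc3cc(O)c(CC=C(C)C)cc3C2=O)ccc1O | target

**Step count and risks**

Total steps: 12. Longest linear sequence: 9 (steps 4–12, from 7 to 20).

Steps most likely to fail:

Step 9. Radical escape from the solvent cage, competing photochemistry or polymerization of the 2-arylacrylate unit, or inefficient excitation of the ester chromophore could leave little rearranged ketone. The fallback is the classical deoxybenzoin construction of ring C; it sets out from 7 and 1 and returns at 17. NaOH then acid converts 7 into 2-(3-bromo-4-hydroxyphenyl)acetic acid F1. BF3·OEt2 at 85 °C joins F1 to 1 by C-acylation para to a hydroxyl, giving 1-(5-bromo-2,4-dihydroxyphenyl)-2-(3-bromo-4-hydroxyphenyl)ethan-1-one F2. Paraformaldehyde and Et2NH in EtOH methylenate the benzylic CH2 and the ortho hydroxyl closes ring C, giving rac-6-bromo-3-(3-bromo-4-hydroxyphenyl)-7-hydroxychroman-4-one F3. TIPSOTf/2,6-lutidine gives rac-6-bromo-3-[3-bromo-4-(triisopropylsilyloxy)phenyl]-7-(triisopropylsilyloxy)chroman-4-one F4. A twofold Stille coupling (tributyl(3-methylbut-2-en-1-yl)stannane, Pd(PPh3)4, DMF, 100 °C) then installs both prenyl groups and delivers 17.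

Step 10. The silyl group para to the ketone could be lost under formate/amine, which would deactivate the ketone, or enolization at C3 could be slower than reduction, so that the dynamic resolution stays incomplete and selectivity erodes. The fallback sets the centre by enantioselective protonation instead of reduction; it sets out from 17 and returns at 19. KN(SiMe3)2 at −78 °C and allyl chloroformate give the enol carbonate 6-(3-methylbut-2-en-1-yl)-3-[3-(3-methylbut-2-en-1-yl)-4-(triisopropylsilyloxy)phenyl]-7-(triisopropylsilyloxy)-2H-chromen-4-yl prop-2-en-1-yl carbonate F5. Pd2(dba)3 with a t-BuPHOX ligand and Meldrum's acid as proton donor (decarboxylative asymmetric protonation of the palladium enolate) should then give 19 directly, the hand of the ligand being chosen to deliver R at C3.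

Step 12. Slow cleavage of the hindered silyl ether next to the prenyl group could force long exposure to fluoride, with enolization at C3 and erosion of enantiopurity. The fallback moves the desilylation to the alcohol stage; it sets out from 18 and returns at 20. Bu4NF/AcOH in THF removes both silyl groups while C3 is not α to a carbonyl, giving (3R,4R)-3-[4-hydroxy-3-(3-methylbut-2-en-1-yl)phenyl]-6-(3-methylbut-2-en-1-yl)chroman-4,7-diol F6. Activated MnO2 in acetone should then oxidize only the benzylic C4 carbinol, which is activated by the para hydroxyl, and give 20 under neutral conditions.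

**Further compounds**

F1 | step 9 | 2-(3-bromo-4-hydroxyphenyl)acetic acid | OC(=O)Cc1ccc(O)c(Br)c1
F2 | step 9 | 1-(5-bromo-2,4-dihydroxyphenyl)-2-(3-bromo-4-hydroxyphenyl)ethan-1-one | O=C(Cc1ccc(O)c(Br)c1)c1cc(Br)c(O)cc1O
F3 | step 9 | rac-6-bromo-3-(3-bromo-4-hydroxyphenyl)-7-hydroxychroman-4-one | O=C1c2cc(Br)c(O)cc2OCC1c1ccc(O)c(Br)c1
F4 | step 9 | rac-6-bromo-3-[3-bromo-4-(triisopropylsilyloxy)phenyl]-7-(triisopropylsilyloxy)chroman-4-one | O=C1c2cc(Br)c(O[Si](C(C)C)(C(C)C)C(C)C)cc2OCC1c1ccc(O[Si](C(C)C)(C(C)C)C(C)C)c(Br)c1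
F5 | step 10 | 6-(3-methylbut-2-en-1-yl)-3-[3-(3-methylbut-2-en-1-yl)-4-(triisopropylsilyloxy)phenyl]-7-(triisopropylsilyloxy)-2H-chromen-4-yl prop-2-en-1-yl carbonate | C=CCOC(=O)OC1=C(c2ccc(O[Si](C(C)C)(C(C)C)C(C)C)c(CC=C(C)C)c2)COc2cc(O[Si](C(C)C)(C(C)C)C(C)C)c(CC=C(C)C)cc21
F6 | step 12 | (3R,4R)-3-[4-hydroxy-3-(3-methylbut-2-en-1-yl)phenyl]-6-(3-methylbut-2-en-1-yl)chroman-4,7-diol | CC(C)=CCc1cc([C@@H]2COc3cc(O)c(CC=C(C)C)cc3[C@@H]2O)ccc1O
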